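The constants to carry over are read from the last samples of spring and dusk, with Rx at 2.2 mol% and 4.9 mol% and the other charges equal.

| setting | spring | dusk | noon | flask |
|---|---|---|---|---|
| Jo | 0.94 M | 0.94 M | 0.94 M | 0.94 M |
| Ux | 0.80 equiv | 0.80 equiv | 0.80 equiv | 0.800 equiv |
| Kj | 0.282 M | 0.282 M | 0.56 M | 0.282 M |
| Rx | 2.2 mol% | 4.9 mol% | 3.3 mol% | 3.3 mol% |
| remark | run made earlier | run made earlier | run made earlier |  |

- spring (time / min: Xo / %): 1.50: 0; 5.00: 8; 8.00: 8; 12.0: 12; 20.0: 18; 25.0: 23
- dusk (time / min: Xo / %): 2.00: 5; 3.00: 2; 5.00: 12; 8.00: 19; 15.0: 35; 25.0: 45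
- noon (time / min: Xo / %): 2.00: 1; 4.00: 4; 6.00: 9; 12.0: 17; 25.0: 24

(scatter of a reading: 2 percentage points)

- no earlier run changes the charge of Ux; that part of a forecast is a guess

1. apparent order in Rx when 20 % of the Jo are converted (percent change of the rate of making Xo for one percent more Rx charged)
2. factor on the rate of making Xo when 20 % of the Jo are converted if Ux is charged twice over

Treating Xo as first-order growth towards the Jo charged, the integrated law gives a constant equal to minus the logarithm of the fraction of the Jo charged not read as Xo, divided by the time. That is 0.0105 /min for spring and 0.0239 /min for dusk, and so an apparent order in Rx of 1.03 in this reckoning. Averaging the two constants per unit of loading and scaling to the loading of this flask gives 0.0159 /min, the flask constant.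

For whoever takes over the bench: this flask, charged with Jo, Ux, Kj and Rx, should show Xo at 27.2 % of the Jo charged after 20.0 min and 47.0 % after 40.0 min. Leave Kj at 0.282 M, the charge at which the constant was read. No earlier run changes the charge of Ux, so this reckoning offers no factor for it.

The forecast puts the order at 1.15, higher than this reckoning, and the factor for doubled Ux at 1.7: "I guess partial order, about 1.7".

The simulation of this flask gives an order of 1.3 and a factor of 1.01.

    Jo + Rx → Ty (k = 1.93 /M/min)
    Ux + Ty ⇌ Uv (K = 87.0 /M, k = 97.2 /M/min)
    Uv → Gu + Qi (k = 1.69 /min)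
    Qi → Rx + Xo (k = 1.68 /min)
    Uv + Kj → Zo (k = 0.268 /M/min)

This flask holds Xo at 27.1 % after 20.0 min and 43.3 % after 40.0 min, against the 27.2 % and 47.0 % from the flask constant. In noon, at the same loading but with Kj at 0.56 M, that constant gives 32.8 % after 25.0 min, and the reading is 24 %. In this flask after 40.0 min, Uv goes on to Gu and Qi 24 times as fast as it passes with Kj into Zo. Even so, Zo, the off-cycle form of the catalyst, holds 57.3 % of the catalyst charged at that time and 98.2 % after 400 min.

The earlier runs and the new flask were computed with made-up constants, and the scatter is random.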